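Assumption: (2S)-naringenin of ≥98 % ee (citrus-derived) can be bought, and ethyl 3-[4-(benzyloxy)phenyl]-3-oxopropanoate and 3,5-bis(benzyloxy)phenol are catalogue compounds.

**Retrosynthetic overview**
- The last step is a neutral hydrogenolysis of three benzyl ethers, so the heat- and base-labile flavanone C2 centre never meets harsh conditions.
- The C3–O–aryl ether is cut into the free 4'-OH of (2S)-sakuranetin and a flavon-3-ylboronic acid, joined by a Cu(II) coupling at room temperature.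
- The boronic acid comes from C3-lithiation and borylation of tri-O-benzylapigenin.
- The flavone pyranone ring is the only ring built. An aroylketene (β-keto ester minus EtOH) adds in a hetero-[4+2] across the enolic C=C of 3,5-bis(benzyloxy)phenol, and loss of water follows.
- The three flavanone rings and the stereocentre are bought in (2S)-naringenin, which needs only 7-O-methylation. All other arene rings are bought.

**Route**

Step 1
Reactants: 1 (2S)-naringenin
Product: 2 (2S)-sakuranetin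
Conditions: MeOH (1.05 equiv), PPh3, DIAD (1.1 equiv each), THF, 0 °C → rt
Reagents that add atoms: methanol, CO
Why: In this Mitsunobu etherification the betaine deprotonates only the most acidic 7-OH (the 5-OH is chelated to C4=O and the 4'-OH is about 2 pKa units weaker), and because no free base is present the retro-oxa-Michael racemisation of the bought (2S) centre cannot start.

Step 2
Reactants: 3 ethyl 3-[4-(benzyloxy)phenyl]-3-oxopropanoate, 4 3,5-bis(benzyloxy)phenol
Product: 7 5,7-bis(benzyloxy)-2-[4-(benzyloxy)phenyl]-4H-chromen-4-one, via aroylketene 5 (not isolated), via 8a-hydroxy cycloadduct 6 (not isolated)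
Conditions: neat, 3 (1.3 equiv), 240 °C (µW), 15 min, N2 sweep (–EtOH, –H2O)
Reagents that add atoms: none
Why: In this Mentzer pyrone synthesis, thermal loss of EtOH from the enol of 3 gives aroylketene 5, whose O=C–C=C oxadiene adds in a hetero-Diels–Alder [4+2] across the enolic C1(OH)=C2 bond of the electron-rich phenol (C2 to the ketene carbon, aroyl O to C1) to give 6, and loss of water rearomatises it to the flavone; no stereocentre is present, so the heat does no harm.

Step 3
Reactants: 7 5,7-bis(benzyloxy)-2-[4-(benzyloxy)phenyl]-4H-chromen-4-one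
Product: 10 {5,7-bis(benzyloxy)-2-[4-(benzyloxy)phenyl]-4-oxo-4H-chromen-3-yl}boronic acid, via 3-lithioflavone 8 (not isolated), via lithium triisopropyl borate 9 (not isolated)
Conditions: B(OiPr)3 (3 equiv), LDA (1.5 equiv, in-situ quench), THF, –78 → –20 °C; 1 M HCl, 0 °C
Reagents that add atoms: triisopropyl borate, CC(C)OB(OC(C)C)OC(C)C; water, O
Why: This is a carbonyl-directed deprotonation with electrophilic borylation, in which C3–H is the kinetically most acidic site of a flavone (Li is held by C4=O), the borate traps the vinyl-lithium as it forms, and benzyl ethers are inert to LDA at –78 °C.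

Step 4
Reactants: 2 (2S)-sakuranetin, 10 {5,7-bis(benzyloxy)-2-[4-(benzyloxy)phenyl]-4-oxo-4H-chromen-3-yl}boronic acid (2 equiv)
Product: 11 (2S)-2-[4-({5,7-bis(benzyloxy)-2-[4-(benzyloxy)phenyl]-4-oxo-4H-chromen-3-yl}oxy)phenyl]-5-hydroxy-7-methoxy-2,3-dihydro-4H-chromen-4-one
Conditions: Cu(OAc)2 (2 equiv), pyridine (5 equiv), 4 Å MS, CH2Cl2, dry air, rt, 36 h
Reagents that add atoms: none
Why: In this Chan–Lam–Evans oxidative C–O coupling (transmetalation to the Cu(II) phenoxide, then reductive elimination from Cu(III)) only the free 4'-OH reacts because the 5-OH is locked in its hydrogen bond, and room temperature with pyridine as the only base leaves the (2S) centre untouched, with ee checked by chiral HPLC.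

Step 5
Reactants: 11 (2S)-tri-O-benzyl biflavonoid ether
Product: 12 CNP0173006.1, (2S)-2-(4-{[5,7-dihydroxy-2-(4-hydroxyphenyl)-4-oxo-4H-chromen-3-yl]oxy}phenyl)-5-hydroxy-7-methoxy-2,3-dihydro-4H-chromen-4-one
Conditions: H2 (1 atm), 10 % Pd/C, EtOAc–MeOH, rt
Reagents that add atoms: none
Why: Neutral hydrogenolysis removes the three aryl benzyl ethers while the methyl ether, the tetrasubstituted C2=C3 enol ether, the chelated ketone and the cyclic C2–O bond survive at 1 atm and rt, and without acid or base the stereocentre is retained.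

**Compound list**
1 | (2S)-naringenin | Oc1cc(O)c2c(c1)O[C@H](c1ccc(O)cc1)CC2=O | starting material
2 | (2S)-sakuranetin | COc1cc(O)c2c(c1)O[C@H](c1ccc(O)cc1)CC2=O | intermediate
3 | ethyl 3-[4-(benzyloxy)phenyl]-3-oxopropanoate | CCOC(=O)CC(=O)c1ccc(OCc2ccccc2)cc1 | starting material
4 | 3,5-bis(benzyloxy)phenol | Oc1cc(OCc2ccccc2)cc(OCc2ccccc2)c1 | starting material
5 | [4-(benzyloxy)benzoyl]ketene | O=C=CC(=O)c1ccc(OCc2ccccc2)cc1 | intermediate
6 | 5,7-bis(benzyloxy)-2-[4-(benzyloxy)phenyl]-8a-hydroxy-4a,8a-dihydro-4H-chromen-4-one (racemic, transient) | O=C1C=C(c2ccc(OCc3ccccc3)cc2)OC2(O)C=C(OCc3ccccc3)C=C(OCc3ccccc3)C12 | intermediate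
7 | 5,7-bis(benzyloxy)-2-[4-(benzyloxy)phenyl]-4H-chromen-4-one (tri-O-benzylapigenin) | O=c1cc(-c2ccc(OCc3ccccc3)cc2)oc2cc(OCc3ccccc3)cc(OCc3ccccc3)c12 | intermediate
8 | 3-lithio derivative of 7 | [Li]c1c(-c2ccc(OCc3ccccc3)cc2)oc2cc(OCc3ccccc3)cc(OCc3ccccc3)c2c1=O | intermediate
9 | lithium triisopropoxy(flavon-3-yl)borate | [Li+].CC(C)O[B-](OC(C)C)(OC(C)C)c1c(-c2ccc(OCc3ccccc3)cc2)oc2cc(OCc3ccccc3)cc(OCc3ccccc3)c2c1=O | intermediate
10 | {5,7-bis(benzyloxy)-2-[4-(benzyloxy)phenyl]-4-oxo-4H-chromen-3-yl}boronic acid | OB(O)c1c(-c2ccc(OCc3ccccc3)cc2)oc2cc(OCc3ccccc3)cc(OCc3ccccc3)c2c1=O | intermediate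
11 | (2S)-tri-O-benzyl ether of the target | COc1cc(O)c2c(c1)O[C@H](c1ccc(Oc3c(-c4ccc(OCc5ccccc5)cc4)oc4cc(OCc5ccccc5)cc(OCc5ccccc5)c4c3=O)cc1)CC2=O | intermediate
12 | CNP0173006.1 | COc1cc(O)c2c(c1)O[C@H](c1ccc(Oc3c(-c4ccc(O)cc4)oc4cc(O)cc(O)c4c3=O)cc1)CC2=O | target

**Step count**
- Total steps: 5.
- Longest linear sequence: 4 steps (3/4 → 7 → 10 → 11 → 12).

**Steps most likely to fail**

Step 4. The flanked, electron-rich alkenylboronic acid may protodeboronate or oxidise faster than it couples.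
- The fallback sets out from 2 and comes back at 12. It forms the ether at an sp3 carbon by carbenoid O–H insertion and closes the pyranone afterwards.
- 2',4',6'-Tris(benzyloxy)acetophenone and methyl 4-(benzyloxy)benzoate (LiHMDS, THF) give 1-[4-(benzyloxy)phenyl]-3-[2,4,6-tris(benzyloxy)phenyl]propane-1,3-dione F1.
- Regitz diazo transfer (p-ABSA, Et3N, MeCN) gives the 2-diazo-1,3-diketone F2.
- Rh2(OAc)4 (1 mol %) in CH2Cl2 at 40 °C, with F2 added slowly to 2, gives the 2-aryloxy-1,3-diketone F3.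
- H2 over Pd/C gives the debenzylated 2-aryloxy-1,3-diketone F4, which cyclodehydrates with catalytic TsOH in EtOAc at rt to 12.

Step 3. Lithiation may be incomplete, or the boronic acid may be lost on work-up.
- The fallback sets out from 7 and comes back at 10. It uses electrophilic halogenation and Pd catalysis instead of a carbanion.
- I2 and CAN in MeCN at 60 °C give 5,7-bis(benzyloxy)-2-[4-(benzyloxy)phenyl]-3-iodo-4H-chromen-4-one F5.
- PdCl2(dppf), B2pin2 and KOAc in dioxane at 80 °C give the flavon-3-yl pinacol boronate F6.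
- NaIO4 and NH4OAc in aqueous acetone convert F6 into 10.

Step 2. The dibenzyl ether is less reactive than phloroglucinol, and benzyl groups may migrate at 240 °C.
- The fallback sets out from 4 and comes back at 7. It replaces the thermal reaction by a stepwise ionic acyl-transfer sequence.
- Ac2O and BF3·OEt2 give 1-[2,4-bis(benzyloxy)-6-hydroxyphenyl]ethanone F7.
- 4-(Benzyloxy)benzoyl chloride in pyridine gives 2-acetyl-3,5-bis(benzyloxy)phenyl 4-(benzyloxy)benzoate F8.
- KOH in pyridine at 50 °C (Baker–Venkataraman) gives 1-[2,4-bis(benzyloxy)-6-hydroxyphenyl]-3-[4-(benzyloxy)phenyl]propane-1,3-dione F9.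
- Catalytic H2SO4 in AcOH closes F9 to 7.

**Further compounds**
F1 | step 4 | 1-[4-(benzyloxy)phenyl]-3-[2,4,6-tris(benzyloxy)phenyl]propane-1,3-dione | O=C(CC(=O)c1c(OCc2ccccc2)cc(OCc2ccccc2)cc1OCc1ccccc1)c1ccc(OCc2ccccc2)cc1
F2 | step 4 | 1-[4-(benzyloxy)phenyl]-2-diazo-3-[2,4,6-tris(benzyloxy)phenyl]propane-1,3-dione | O=C(c1ccc(OCc2ccccc2)cc1)C(=[N+]=[N-])C(=O)c1c(OCc2ccccc2)cc(OCc2ccccc2)cc1OCc1ccccc1
F3 | step 4 | 2-aryloxy-1,3-diketone from O–H insertion into 2 (epimeric at the diketone carbon, 2S in the flavanone) | COc1cc(O)c2c(c1)O[C@H](c1ccc(OC(C(=O)c3ccc(OCc4ccccc4)cc3)C(=O)c3c(OCc4ccccc4)cc(OCc4ccccc4)cc3OCc3ccccc3)cc1)CC2=O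
F4 | step 4 | debenzylated 2-aryloxy-1,3-diketone (2S in the flavanone) | COc1cc(O)c2c(c1)O[C@H](c1ccc(OC(C(=O)c3ccc(O)cc3)C(=O)c3c(O)cc(O)cc3O)cc1)CC2=O
F5 | step 3 | 5,7-bis(benzyloxy)-2-[4-(benzyloxy)phenyl]-3-iodo-4H-chromen-4-one | Ic1c(-c2ccc(OCc3ccccc3)cc2)oc2cc(OCc3ccccc3)cc(OCc3ccccc3)c2c1=O
F6 | step 3 | flavon-3-yl pinacol boronate | CC1(C)OB(OC1(C)C)c1c(-c2ccc(OCc3ccccc3)cc2)oc2cc(OCc3ccccc3)cc(OCc3ccccc3)c2c1=O
F7 | step 2 | 1-[2,4-bis(benzyloxy)-6-hydroxyphenyl]ethanone | CC(=O)c1c(O)cc(OCc2ccccc2)cc1OCc1ccccc1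
F8 | step 2 | 2-acetyl-3,5-bis(benzyloxy)phenyl 4-(benzyloxy)benzoate | CC(=O)c1c(OC(=O)c2ccc(OCc3ccccc3)cc2)cc(OCc2ccccc2)cc1OCc1ccccc1
F9 | step 2 | 1-[2,4-bis(benzyloxy)-6-hydroxyphenyl]-3-[4-(benzyloxy)phenyl]propane-1,3-dione | O=C(CC(=O)c1c(O)cc(OCc2ccccc2)cc1OCc1ccccc1)c1ccc(OCc2ccccc2)cc1
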